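**Strategy.** The oxolane ring (O1, C2, C3, C4, C5) is reached by strain-release enlargement of a cyclopropane that already holds C3, C4 and C5. The disconnection rests on the fact that C3 and C4 each carry a benzylic carbon that can stand at the ketone level. In an enantiopure trans-1,2-diaroylcyclopropane, iodide opens the C3–C5 bond, the enolate at C3 adds to formaldehyde (new C2–C3 bond) and the alkoxide O1 closes onto C5. One operation thus inserts O1–C2, builds the twofold-symmetric trans-3,4-diaroyloxolane and keeps the cyclopropane chirality. A matched double ketone reduction and desilylation finish the target.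

Key step: step 4

Assumption: (1S,2S)-cyclopropane-1,2-dicarboxylic acid (3) is bought as the single enantiomer; paraformaldehyde serves as the source of monomeric formaldehyde.

**Route**

Step 1
Reactants: 1 4-bromo-2-methoxyphenol
Product: 2 (4-bromo-2-methoxyphenoxy)triisopropylsilane
Conditions: TIPSCl, imidazole, DMF, rt
Reagents that add atoms: triisopropylsilyl chloride, CC(C)[Si](Cl)(C(C)C)C(C)C
Why: Imidazole-promoted O-silylation masks the phenol, which would quench the aryllithium of step 3, as a triisopropylsilyl ether that survives organolithium, MgI2 and borane and is removed by fluoride at the end.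

Step 2
Reactants: 3 (1S,2S)-cyclopropane-1,2-dicarboxylic acid
Product: 4 (1S,2S)-N1,N2-dimethoxy-N1,N2-dimethylcyclopropane-1,2-dicarboxamide
Conditions: CDI, CH2Cl2, rt; then MeNHOMe·HCl, rt
Reagents that add atoms: N,O-dimethylhydroxylamine hydrochloride, CNOC.Cl
Why: Carboxyl activation as the bis(acyl imidazole) and aminolysis give the bis(Weinreb amide) without touching the non-enolisable cyclopropane C–H bonds, so the trans (1S,2S) configuration is carried over unchanged.

Step 3
Reactants: 2 (4-bromo-2-methoxyphenoxy)triisopropylsilane; 4 (1S,2S)-N1,N2-dimethoxy-N1,N2-dimethylcyclopropane-1,2-dicarboxamide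
Product: 6 (1S,2S)-1,2-bis[3-methoxy-4-(triisopropylsilyloxy)benzoyl]cyclopropane, via aryllithium 5 (not isolated)
Conditions: 2 (2.4 equiv), n-BuLi, THF, −78 °C; then 4, −78 → 0 °C; H2O
Reagents that add atoms: none
Why: Bromine–lithium exchange on 2 gives aryllithium 5, which adds once to each amide because the chelated tetrahedral intermediate of the Weinreb ketone synthesis holds until work-up; no stereocentre is touched.

Step 4
Reactants: 6 (1S,2S)-1,2-bis[3-methoxy-4-(triisopropylsilyloxy)benzoyl]cyclopropane
Product: 9 (3R,4R)-3,4-bis[3-methoxy-4-(triisopropylsilyloxy)benzoyl]oxolane, via iodo enolate 7 (not isolated), via iodo aldol 8 (not isolated)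
Conditions: MgI2 (1.2 equiv), paraformaldehyde (excess), THF, rt → 50 °C, sealed vessel
Reagents that add atoms: formaldehyde (charged as paraformaldehyde), C=O
Why: MgI2 binds an aryl ketone and iodide opens the strained ring by SN2 attack at the unsubstituted cyclopropane CH2 (future C5), cleaving C3–C5 to give the (Z)-magnesium enolate 7; its aldol addition to formaldehyde forms C2–C3, and the aldolate oxygen of 8 (future O1) displaces the primary iodide to close the oxolane, returning MgI2. The closest known reaction type is the magnesium iodide ring expansion of acyl cyclopropanes with C=X partners, together with the halide-triggered ring-opening aldol of aryl cyclopropyl ketones and aldehydes. The oxolane closes in the 5-exo-tet mode. C4 is not touched and keeps its configuration; the new stereocentre C3 is set by C4, because with the C4–H bond eclipsing the enolate (allylic 1,3-strain) formaldehyde should enter anti to the C4 aroyl group, which leads to the trans ring, the isomer also favoured in the ring-closing transition state. The step needs iodide to attack the CH2 group and not an acyl-bearing carbon, which sterics and the unfavourable positive charge next to a carbonyl secure, while the twofold symmetry makes the two possible C–CH2 cleavages identical. Trapping by formaldehyde must outrun re-closure of 7, since re-closure through the cis cyclopropane would cost enantiopurity.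

Step 5
Reactants: 9 (3R,4R)-3,4-bis[3-methoxy-4-(triisopropylsilyloxy)benzoyl]oxolane
Product: 10 (3R,4R)-3,4-bis{(S)-hydroxy[3-methoxy-4-(triisopropylsilyloxy)phenyl]methyl}oxolane
Conditions: (R)-Me-CBS oxazaborolidine [(R)-1-methyl-3,3-diphenyltetrahydro-1H,3H-pyrrolo[1,2-c][1,3,2]oxazaborole] (0.3 equiv), BH3·SMe2, THF, −20 °C; MeOH quench
Reagents that add atoms: none
Why: Corey–Bakshi–Shibata reduction: the (R)-oxazaborolidine directs hydride to the face of each aryl ketone that gives the (S)-carbinol (aryl as the large group), and this agrees with the Felkin–Anh and ring-oxygen chelation preference of the (3R,4R) substrate, so the two new stereocentres should form under matched double control.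

Step 6
Reactants: 10 (3R,4R)-3,4-bis{(S)-hydroxy[3-methoxy-4-(triisopropylsilyloxy)phenyl]methyl}oxolane
Product: 11 (3R,4R)-3,4-bis[(S)-hydroxy(4-hydroxy-3-methoxyphenyl)methyl]oxolane (target CNP0157038.3)
Conditions: TBAF, AcOH, THF, 0 °C
Reagents that add atoms: none
Why: Fluoride cleaves the two aryl silyl ethers (desilylation) while the acetic acid buffer keeps the phenoxide concentration low and so protects the p-hydroxybenzylic alcohols from quinone methide formation; no stereocentre is involved.

**Compound list**

1 | 4-bromo-2-methoxyphenol | COc1cc(Br)ccc1O | starting material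
2 | (4-bromo-2-methoxyphenoxy)triisopropylsilane | COc1cc(Br)ccc1O[Si](C(C)C)(C(C)C)C(C)C | intermediate
3 | (1S,2S)-cyclopropane-1,2-dicarboxylic acid | OC(=O)[C@H]1C[C@@H]1C(=O)O | starting material
4 | (1S,2S)-N1,N2-dimethoxy-N1,N2-dimethylcyclopropane-1,2-dicarboxamide | CON(C)C(=O)[C@H]1C[C@@H]1C(=O)N(C)OC | intermediate
5 | [3-methoxy-4-(triisopropylsilyloxy)phenyl]lithium | COc1cc([Li])ccc1O[Si](C(C)C)(C(C)C)C(C)C | intermediate (not isolated)
6 | (1S,2S)-1,2-bis[3-methoxy-4-(triisopropylsilyloxy)benzoyl]cyclopropane | O=C(c1ccc(O[Si](C(C)C)(C(C)C)C(C)C)c(OC)c1)[C@H]1C[C@@H]1C(=O)c1ccc(O[Si](C(C)C)(C(C)C)C(C)C)c(OC)c1 | intermediate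
7 | iodomagnesium (1Z,3S)-3-(iodomethyl)-4-oxo-1,4-bis[3-methoxy-4-(triisopropylsilyloxy)phenyl]but-1-en-1-olate | O=C(c1ccc(O[Si](C(C)C)(C(C)C)C(C)C)c(OC)c1)[C@@H](CI)/C=C(\O[Mg]I)c1ccc(O[Si](C(C)C)(C(C)C)C(C)C)c(OC)c1 | intermediate (not isolated)
8 | (2R,3S)-2-(hydroxymethyl)-3-(iodomethyl)-1,4-bis[3-methoxy-4-(triisopropylsilyloxy)phenyl]butane-1,4-dione (in the flask as its magnesium alkoxide) | O=C(c1ccc(O[Si](C(C)C)(C(C)C)C(C)C)c(OC)c1)[C@@H](CI)[C@H](CO)C(=O)c1ccc(O[Si](C(C)C)(C(C)C)C(C)C)c(OC)c1 | intermediate (not isolated)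
9 | (3R,4R)-3,4-bis[3-methoxy-4-(triisopropylsilyloxy)benzoyl]oxolane | O=C(c1ccc(O[Si](C(C)C)(C(C)C)C(C)C)c(OC)c1)[C@H]1COC[C@@H]1C(=O)c1ccc(O[Si](C(C)C)(C(C)C)C(C)C)c(OC)c1 | intermediate
10 | (3R,4R)-3,4-bis{(S)-hydroxy[3-methoxy-4-(triisopropylsilyloxy)phenyl]methyl}oxolane | COc1cc([C@@H](O)[C@H]2COC[C@@H]2[C@H](O)c2ccc(O[Si](C(C)C)(C(C)C)C(C)C)c(OC)c2)ccc1O[Si](C(C)C)(C(C)C)C(C)C | intermediate
11 | (3R,4R)-3,4-bis[(S)-hydroxy(4-hydroxy-3-methoxyphenyl)methyl]oxolane | COc1cc([C@@H](O)[C@H]2COC[C@@H]2[C@H](O)c2ccc(O)c(OC)c2)ccc1O | target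

**Step count and risks**

Total step count: 6. Longest linear sequence: 5 steps (steps 2, 3, 4, 5, 6 from 3; equally steps 1, 3, 4, 5, 6 from 1).

Steps most likely to fail:

Step 4. Iodide may attack an acyl-bearing ring carbon instead of the CH2 group. The opened enolate may re-close through the cis cyclopropane and erode enantiopurity. The magnesium aldolate may be too slow in displacing iodide, so that retro-aldol cleavage or C-alkylation back to a cyclopropane takes over. Fallback, setting out from 6 and coming back at 9: the cascade is taken apart into separately controlled stages. Compound 6 is opened with trimethylsilyl iodide in CH2Cl2 at −40 °C to the (2S,3Z)-γ-iodo trimethylsilyl enol ether F1. A Mukaiyama hydroxymethylation of F1 with aqueous formaldehyde and Sc(OTf)3 in THF gives the iodo aldol 8, which is isolated this time. Ag2O in CH2Cl2 then closes the ether by 5-exo-tet displacement under non-basic conditions to give 9.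

Step 5. Hydride may be delivered to the wrong carbonyl face at one or both ketones if the intrinsic bias of the substrate opposes the catalyst, leaving a mixture of carbinol epimers. Fallback, setting out from 9 and coming back at 10: the stereocentres are corrected by inversion instead of being set directly. Compound 9 is reduced with the enantiomeric (S)-oxazaborolidine and BH3·SMe2 to the epimeric (R,R)-diol F2. Both carbinols are then inverted by Mitsunobu esterification (4-nitrobenzoic acid, PPh3, DIAD, THF, −20 °C) to the (S,S)-bis(4-nitrobenzoate) F3. Methanolysis with K2CO3 in MeOH at 0 °C returns 10.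

Step 3. The second acyl substitution may stall at the mono-ketone, or the aryllithium may be consumed by butylation and proton transfer before it reaches the hindered second amide. Fallback, setting out from 3 and 5 and coming back at 6: the ketones are made by palladium-catalysed acyl coupling instead of organolithium addition. Diacid 3 is converted with ethanethiol, DCC and DMAP into S,S'-diethyl (1S,2S)-cyclopropane-1,2-bis(carbothioate) F4. Aryllithium 5 is transmetalated with ZnCl2 to [3-methoxy-4-(triisopropylsilyloxy)phenyl]zinc chloride F5. Fukuyama coupling of F4 with F5 under PdCl2(PPh3)2 in THF/toluene gives 6.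

Further compounds
F1 | step 4 | (2S,3Z)-2-(iodomethyl)-1,4-bis[3-methoxy-4-(triisopropylsilyloxy)phenyl]-4-(trimethylsilyloxy)but-3-en-1-one | O=C(c1ccc(O[Si](C(C)C)(C(C)C)C(C)C)c(OC)c1)[C@@H](CI)/C=C(\O[Si](C)(C)C)c1ccc(O[Si](C(C)C)(C(C)C)C(C)C)c(OC)c1
F2 | step 5 | (3R,4R)-3,4-bis{(R)-hydroxy[3-methoxy-4-(triisopropylsilyloxy)phenyl]methyl}oxolane | COc1cc([C@H](O)[C@H]2COC[C@@H]2[C@@H](O)c2ccc(O[Si](C(C)C)(C(C)C)C(C)C)c(OC)c2)ccc1O[Si](C(C)C)(C(C)C)C(C)C
F3 | step 5 | (3R,4R)-3,4-bis{(S)-(4-nitrobenzoyloxy)[3-methoxy-4-(triisopropylsilyloxy)phenyl]methyl}oxolane | COc1cc([C@@H](OC(=O)c3ccc(cc3)[N+](=O)[O-])[C@H]2COC[C@@H]2[C@H](OC(=O)c3ccc(cc3)[N+](=O)[O-])c2ccc(O[Si](C(C)C)(C(C)C)C(C)C)c(OC)c2)ccc1O[Si](C(C)C)(C(C)C)C(C)C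
F4 | step 3 | S,S'-diethyl (1S,2S)-cyclopropane-1,2-bis(carbothioate) | CCSC(=O)[C@H]1C[C@@H]1C(=O)SCC
F5 | step 3 | [3-methoxy-4-(triisopropylsilyloxy)phenyl]zinc chloride | COc1cc([Zn]Cl)ccc1O[Si](C(C)C)(C(C)C)C(C)C
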